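The pitfall I watched for with a slow feed was to treat it as Sunday's flask in slow motion, with the same chemistry merely delayed. The earlier runs varied Q and held D and J, and I had these flasks and questions before me:

| flask | Q | D | J | remark | time |
|---|---|---|---|---|---|
| south-west | 20 mM | 22 mM | 20 mM | run made earlier |  |
| north-east | 28 mM | 22 mM | 20 mM | run made earlier |  |
| south-east | 44 mM | 22 mM | 20 mM | run made earlier |  |
| Sunday's | 20 mM | 22.0 mM | 20.0 mM | everything together at the start | 4.0 h |
| Friday's | 20 mM | 22.0 mM | 20.0 mM (fed, over 2.5 h) | all else is in the flask from the start; the feed brings no volume worth counting | 4.0 h |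
| Saturday's | 20 mM | 22.0 mM (fed, over 2.5 h) | 20.0 mM | all else is in the flask from the start; the feed brings no volume worth counting | 4.0 h |

| run | time / h | G / % |
|---|---|---|
| south-west | 0.667 | 19 |
| south-west | 1.33 | 14 |
| south-west | 2.00 | 12 |
| south-west | 2.50 | 10 |
| south-west | 3.00 | 14 |
| south-west | 4.00 | 10 |
| north-east | 0.333 | 23 |
| north-east | 1.00 | 15 |
| north-east | 1.50 | 13 |
| north-east | 2.50 | 12 |
| north-east | 4.00 | 10 |
| north-east | 5.00 | 9 |
| south-east | 0.833 | 17 |
| south-east | 1.50 | 15 |
| south-east | 2.50 | 14 |
| south-east | 3.00 | 11 |
| south-east | 4.00 | 8 |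
| south-east | 5.00 | 8 |

(standard deviation of a reading: 1.5 percentage points)



- the flask that comes out highest in amount of G, in percent of the Q charged, or "all alike" when all lie within 1.5 percentage points (Sunday's / Friday's / Saturday's / all alike)
- G at the end, in percent of the Q charged, Sunday's
- G at the end, in percent of the Q charged, Friday's
- G at the end, in percent of the Q charged, Saturday's

I counted turnovers on a ladder of times. On the fastest rung stood whatever forms G: no run read higher later than at its first reading, and the north-east run already read 23% at 0.333 h, so I took that time as an upper limit for one quick turnover. On the next rung stood the feed of 2.5 h, which gave 7.51 as the feed time over that limit, my feed count, and a lower bound. Because the feed outlasted a quick turnover, I expected a fed species, while it still found partners, to stand in a quasi-steady state at no more than its charge divided by the count: 2.66 mM of J in Friday's flask and 2.93 mM of D in Saturday's, against 20.0 mM and 22.0 mM at the start in Sunday's. So I read Friday's as Q and D with J trickling in, and Saturday's as Q and J with D trickling in, which are changes of partners and not delays. On the slowest rung G faded, in the north-east run to 15% at 1.00 h and 9% at 5.00 h, and the south-west run read 10% at 4.00 h, which I took for Sunday's. Since D and J were never varied, I gave no figure for the feeds.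

The forecast named Friday's, with 10% for Sunday's, 12.5% for Friday's and 12% for Saturday's, holding that “Feeding either J or D delays the D+J loss.”

The flasks gave 10.3% for Sunday's, 6.39% for Friday's and 1.31% for Saturday's, so Sunday's came out highest, under this scheme:

    Q + D ⇌ G (K = 230 L mol⁻¹, k = 0.462 L mol⁻¹ s⁻¹)
    J + D → E (k = 0.527 L mol⁻¹ s⁻¹)
    Q + J → X (k = 0.414 L mol⁻¹ s⁻¹)
    D + G → Z (k = 0.0114 L mol⁻¹ s⁻¹)
    G ⇌ L (K = 1.60, k = 1.86 × 10⁻⁴ s⁻¹)

In Friday's flask the mean [J] over the first 2.5 h was 0.601 mM, below the ceiling of 2.66 mM. In Saturday's flask the mean [D] over the same time was 7.95 mM, above its ceiling of 2.93 mM, and at 2.00 h J stood at 0% and Q at 1.14%, while X at 4.00 h held 90.5% of the Q charged.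

The runs are simulated from invented constants, noise included.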